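**Retrosynthetic overview**

1. Numbering used below: 1H-isochromene core O2, C1, C3, C4, C4a, C5, C6, C7, C8, C8a; side chain C9–C11.
2. Last disconnection: the C6–O ester, from diol 20 and the ketal-protected aryl acid 25, followed by one acidolysis of both protecting groups.
3. Key disconnection: the pyran ring is opened at C1–C8a to give the monocyclic dienol ether 17, whose O2 already carries C1 as an O–CH2–SMe group. Compound 17 comes from enal 11 and phosphonate 16 (C3=C4 by Horner–Wadsworth–Emmons olefination).
4. Enabling feature: the ring O2–C1–C8a–C4a–C4–C3 is a cyclized 2-oxoniahexatriene. C8a is the α-carbon of the doubly vinylogous ester O2–C3=C4–C4a=C8a–C8=O (the π-nucleophilic terminus of the dienol ether), and C1 is a CH2 bound only to O2 and C8a, i.e. a latent O-stabilized cation.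
5. Ring order: carbocycle first, from (R)-carvone (ring carbons and C7 methyl from the chiral pool; 6R,7R set by dihydroxylation); pyran second (key step); arene ester last.

Key step: step 13

Remark: (R)-carvone, acrolein, tert-butyl acrylate and 2,3,4-trimethoxy-6-methylbenzaldehyde are taken as commercial; atom labels C1–C11 in all descriptions are those of the target as defined above.

**Route**

Step 1
Reactants: 1 (R)-carvone
Product: 4 (R)-5-acetoxy-2-methylcyclohex-2-en-1-one, via methoxy hydroperoxide 2 (not isolated), via peroxyacetate 3 (not isolated)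
Conditions: O3, CH2Cl2/MeOH, −78 °C; then Ac2O, Et3N, DMAP (cat.), −78 °C → 23 °C
Reagents that add atoms: ozone [O-][O+]=O; methanol CO
Why: Ozonolysis of the isopropenyl group in methanol gives the α-methoxy hydroperoxide, whose peracetate undergoes Criegee rearrangement with retention at the migrating ring carbon, so that the enone is untouched and the carvone stereocenter becomes a C–O stereocenter at the future C4a.

Step 2
Reactants: 4 (R)-5-acetoxy-2-methylcyclohex-2-en-1-one
Product: 5 (1R,5R)-5-acetoxy-2-methylcyclohex-2-en-1-ol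
Conditions: NaBH4, CeCl3·7H2O, MeOH, −78 °C
Reagents that add atoms: none
Why: Luche reduction gives 1,2-reduction only, and axial hydride delivery to the half-chair with the equatorial acetoxy group should give the cis alcohol (new carbinol center R), as in the reduction of carvone to cis-carveol.

Step 3
Reactants: 5 (1R,5R)-5-acetoxy-2-methylcyclohex-2-en-1-ol
Product: 6 triol monoacetate (3,4,5-trihydroxy-4-methylcyclohexyl acetate; 4-OH and 5-OH cis to each other and on the face opposite to the 3-OH and the acetoxy group)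
Conditions: OsO4 (cat.), N-methylmorpholine N-oxide, acetone/H2O, 23 °C
Reagents that add atoms: N-methylmorpholine N-oxide C[N+]1([O-])CCOCC1; water O
Why: Catalytic OsO4 dihydroxylation is a syn addition that should occur anti to the allylic hydroxyl (the usual anti selectivity of cyclic allylic alcohols), reinforced by the cis acetoxy group, which sets the future C6 and C7 (cis-diol, 6R,7R) from the two auxiliary centers.

Step 4
Reactants: 6 triol monoacetate
Product: 7 acetonide alcohol (cis-diol of 6 as isopropylidene acetal, 3-hydroxyl free)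
Conditions: Me2C(OMe)2, PPTS (cat.), CH2Cl2, 23 °C
Reagents that add atoms: 2,2-dimethoxypropane COC(C)(C)OC
Why: Acid-catalyzed transketalization forms the five-membered dioxolane only on the cis-1,2-diol, and the hydroxyl trans to it stays free.

Step 5
Reactants: 7 acetonide alcohol
Product: 8 acetonide diol (future C8 and C4a hydroxyls free)
Conditions: K2CO3 (cat.), MeOH, 0 °C → 23 °C
Reagents that add atoms: none
Why: Base-catalyzed transesterification (methanolysis) removes the acetate at a stage with no ketone in the molecule, so β-elimination cannot compete.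

Step 6
Reactants: 8 acetonide diol
Product: 9 (3aR,7aR)-2,2,3a-trimethyl-7,7a-dihydro-3aH-1,3-benzodioxole-4,6(5H)-dione
Conditions: Dess–Martin periodinane, CH2Cl2, 0 °C → 23 °C
Reagents that add atoms: none
Why: Dess–Martin oxidation of both secondary alcohols under non-basic conditions gives the cyclic 1,3-dione (as its enol) and erases the two auxiliary stereocenters at the future C8 and C4a.

Step 7
Reactants: 9 acetonide 1,3-dione
Product: 10 (3aR,7aR)-2,2,3a-trimethyl-4-oxo-3a,4,7,7a-tetrahydro-1,3-benzodioxol-6-yl trifluoromethanesulfonate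
Conditions: Tf2O, pyridine, CH2Cl2, −78 °C → 0 °C
Reagents that add atoms: triflic anhydride FC(F)(F)S(=O)(=O)OS(=O)(=O)C(F)(F)F
Why: O-Sulfonylation of the dione enol is expected at the oxygen remote from the fully substituted C7 (steric control, as in enol ether formation from 4,4-disubstituted cyclohexane-1,3-diones), leaving the ketone at C8 and the triflate at C4a.

Step 8
Reactants: 10 vinyl triflate
Product: 11 (3aR,7aR)-2,2,3a-trimethyl-4-oxo-3a,4,7,7a-tetrahydro-1,3-benzodioxole-6-carbaldehyde
Conditions: Pd(PPh3)4 (cat.), CO (1 atm), Bu3SnH (slow addition), THF, 50 °C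
Reagents that add atoms: carbon monoxide [C-]#[O+]
Why: Stille-type reductive carbonylation, in which oxidative addition of zerovalent palladium to the vinyl triflate, CO insertion and hydride transfer from tin to the acylpalladium species give the enal and thereby install C4.

Step 9
Reactants: 12 acrolein
Product: 13 diethyl (1-hydroxyprop-2-en-1-yl)phosphonate (racemic)
Conditions: HP(O)(OEt)2, Et3N (cat.), CH2Cl2, 0 °C
Reagents that add atoms: diethyl phosphite CCO[PH](=O)OCC
Why: Amine-catalyzed Pudovik 1,2-addition of the P–H bond to the aldehyde gives the α-hydroxy phosphonate, whose stereocenter is lost later in the olefination.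

Step 10
Reactants: 13 diethyl (1-hydroxyprop-2-en-1-yl)phosphonate; 14 tert-butyl acrylate
Product: 15 tert-butyl (2E)-4-(diethoxyphosphoryl)-4-hydroxybut-2-enoate (racemic)
Conditions: second-generation Hoveyda–Grubbs catalyst [RuCl2(=CH-C6H4-2-OiPr)(H2IMes)] (cat.), 14 in excess, CH2Cl2, 40 °C
Reagents that add atoms: none
Why: Olefin cross-metathesis of a secondary allylic alcohol with an excess of acrylate is selective for the cross product and should give the E-enoate.

Step 11
Reactants: 15 hydroxy phosphonate
Product: 16 tert-butyl (2E)-4-(diethoxyphosphoryl)-4-[(methylsulfanyl)methoxy]but-2-enoate (racemic)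
Conditions: Me2S, (PhCO2)2, MeCN, 0 °C
Reagents that add atoms: dimethyl sulfide CSC
Why: Pummerer-type methylthiomethyl ether formation, in which the alcohol traps the methylthiomethyl cation generated from dimethyl sulfide and benzoyl peroxide under non-basic conditions that avoid phosphonate–phosphate rearrangement; this places the future C1 on the future O2.

Step 12
Reactants: 11 enal; 16 phosphonate
Product: 17 tert-butyl (2E,4Z)-4-[(methylsulfanyl)methoxy]-5-[(3aR,7aR)-2,2,3a-trimethyl-4-oxo-3a,4,7,7a-tetrahydro-1,3-benzodioxol-6-yl]penta-2,4-dienoate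
Conditions: 16, LiN(SiMe3)2, THF, −78 °C; then 11, −78 °C → 0 °C
Reagents that add atoms: none
Why: Horner–Wadsworth–Emmons olefination at the aldehyde (far more electrophilic than the vinylogous ketone) forms C3=C4, and as with α-alkoxy phosphonoacetates the ring carbon should end up trans to the anion-stabilizing enoate arm and cis to the oxygen (4Z), the geometry needed for ring closure.

Step 13
Reactants: 17 dienol methylthiomethyl ether
Product: 19 tert-butyl (E)-3-[(6R,7R)-6,7-(isopropylidenedioxy)-7-methyl-8-oxo-5,6,7,8-tetrahydro-1H-isochromen-3-yl]prop-2-enoate, via sulfonium triflate 18 (not isolated)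
Conditions: MeOTf, 2,6-di-tert-butyl-4-methylpyridine, 4 Å molecular sieves, CH2Cl2, −40 °C → 23 °C
Reagents that add atoms: none
Why: Proposed new method: MeOTf methylates the thioether sulfur of 17 (the softest nucleophile present), and the O–CH2–SMe2(+) sulfonium 18 ionizes with π-participation of the cross-conjugated dienol ether, so that the 2-oxoniahexatriene C1=O2(+)–C3=C4–C4a=C8a closes the C1–C8a bond; the resulting alkoxyallyl cation O2(+)=C3–C4=C4a then loses the C8a proton (α to the C8 ketone) to the hindered pyridine, which restores the C4a=C8a enone. The closest known reaction types are the oxa-Pictet–Spengler and Prins cyclizations of O-tethered oxocarbenium ions (here with a push–pull diene in place of an arene), the S-alkylative unmasking of methylthiomethyl ethers, and the 6π-electrocyclization of 2-azatrienes. The pyran ring is closed in a 6-endo mode, equivalent to a thermally allowed disrotatory 6π-electrocyclization of the oxonia-triene. No stereocenter is formed, and C6 and C7 are not touched. The step needs regioselectivity for C8a, which the tether secures (attack by C4 would give a four-membered ring and C5 is sp3), and it needs the 4Z geometry that places O2 cis to C4a, which step 12 provides and which the low C3=C4 rotation barrier of the push–pull system can correct. The non-nucleophilic base keeps the medium free of TfOH, so the acetonide and the tert-butyl ester should survive.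

Step 14
Reactants: 19 bicyclic acetonide
Product: 20 tert-butyl (E)-3-[(6R,7R)-6,7-dihydroxy-7-methyl-8-oxo-5,6,7,8-tetrahydro-1H-isochromen-3-yl]prop-2-enoate
Conditions: 1 M aq. HCl, THF, 23 °C
Reagents that add atoms: none
Why: Acid-catalyzed acetal hydrolysis frees the cis-diol, while the tert-butyl ester and the push–pull dienol ether (protonated reversibly on the C8 carbonyl oxygen) should tolerate dilute aqueous acid at room temperature.

Step 15
Reactants: 21 2,3,4-trimethoxy-6-methylbenzaldehyde
Product: 22 2,3,4-trihydroxy-6-methylbenzaldehyde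
Conditions: BBr3, CH2Cl2, −78 °C → 23 °C; then H2O
Reagents that add atoms: none
Why: Lewis acid-mediated SN2 demethylation of all three aryl methyl ethers by BBr3, with the aldehyde surviving as its boron chelate.

Step 16
Reactants: 22 2,3,4-trihydroxy-6-methylbenzaldehyde
Product: 23 4-hydroxy-6-methyl-2,2-diphenyl-1,3-benzodioxole-5-carbaldehyde
Conditions: Ph2CCl2, K2CO3, MeCN, 80 °C
Reagents that add atoms: dichlorodiphenylmethane ClC(Cl)(c1ccccc1)c1ccccc1
Why: Double O-alkylation (ketal formation) is selective for the 3,4-catechol pair because the 2-hydroxyl is hydrogen-bonded to the ortho aldehyde and is the least nucleophilic oxygen.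

Step 17
Reactants: 23 hydroxy aldehyde
Product: 24 4-methoxy-6-methyl-2,2-diphenyl-1,3-benzodioxole-5-carbaldehyde
Conditions: MeI, K2CO3, DMF, 40 °C
Reagents that add atoms: iodomethane CI
Why: Williamson methylation of the one remaining phenol.

Step 18
Reactants: 24 methoxy aldehyde
Product: 25 4-methoxy-6-methyl-2,2-diphenyl-1,3-benzodioxole-5-carboxylic acid
Conditions: NaClO2, NaH2PO4, 2-methyl-2-butene, t-BuOH/H2O, 23 °C
Reagents that add atoms: sodium chlorite [Na+].[O-]Cl=O
Why: Pinnick oxidation converts the hindered, electron-rich aldehyde into the acid without a hindered ester hydrolysis, with 2-methyl-2-butene scavenging HOCl.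

Step 19
Reactants: 20 diol; 25 aryl acid
Product: 27 (6R,7R)-3-[(E)-3-tert-butoxy-3-oxoprop-1-enyl]-7-hydroxy-7-methyl-8-oxo-5,6,7,8-tetrahydro-1H-isochromen-6-yl 4-methoxy-6-methyl-2,2-diphenyl-1,3-benzodioxole-5-carboxylate, via acid chloride 26 (not isolated)
Conditions: 25, (COCl)2, DMF (cat.), CH2Cl2, 0 °C → 23 °C, evaporation; then 20, pyridine, DMAP, CH2Cl2, 0 °C → 23 °C
Reagents that add atoms: none
Why: Acid chloride formation followed by DMAP-catalyzed acyl transfer (nucleophilic catalysis, suited to di-ortho-substituted benzoyl chlorides) should esterify the secondary C6 hydroxyl in preference to the tertiary C7 hydroxyl, with retention at C6.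

Step 20
Reactants: 27 protected ester
Product: 28 target, (E)-3-[(6R,7R)-6-(3,4-dihydroxy-2-methoxy-6-methylbenzoyl)oxy-7-hydroxy-7-methyl-8-oxo-5,6,7,8-tetrahydro-1H-isochromen-3-yl]prop-2-enoic acid
Conditions: CF3CO2H/CH2Cl2 (1:2), H2O (5 equiv), 0 °C → 23 °C
Reagents that add atoms: none
Why: Acidolysis cleaves the tert-butyl ester (E1, loss of isobutene) and hydrolyzes the diphenylmethylene ketal in one operation, and it avoids base, which would risk β-elimination of the C6 ester across C5–C6.

**Compound list**

1 | (R)-carvone, (5R)-2-methyl-5-(prop-1-en-2-yl)cyclohex-2-en-1-one | CC1=CC[C@H](CC1=O)C(C)=C | starting material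
2 | (5R)-5-(1-hydroperoxy-1-methoxyethyl)-2-methylcyclohex-2-en-1-one (both epimers at the peroxy carbon) | CC1=CC[C@H](CC1=O)C(C)(OC)OO | intermediate
3 | O-acetyl derivative (peroxyacetate) of 2 | CC1=CC[C@H](CC1=O)C(C)(OC)OOC(C)=O | intermediate
4 | (R)-5-acetoxy-2-methylcyclohex-2-en-1-one | CC1=CC[C@H](CC1=O)OC(C)=O | intermediate
5 | (1R,5R)-5-acetoxy-2-methylcyclohex-2-en-1-ol (hydroxyl cis to acetoxy) | CC1=CC[C@@H](OC(C)=O)C[C@H]1O | intermediate
6 | 3,4,5-trihydroxy-4-methylcyclohexyl acetate; 4-OH and 5-OH cis and on the ring face opposite to the 3-OH and the acetoxy group, 4-methyl on the acetoxy face (C4 and C5 are the future C7 and C6) | O[C@@H]1C[C@@H](OC(C)=O)C[C@@H](O)[C@]1(C)O | intermediate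
7 | 4,5-O-isopropylidene acetal of 6 (3-hydroxyl free) | CC2(C)O[C@@H]1C[C@@H](OC(C)=O)C[C@@H](O)[C@]1(C)O2 | intermediate
8 | acetonide diol from 7 (acetate removed; future C8 and C4a hydroxyls free) | CC2(C)O[C@@H]1C[C@@H](O)C[C@@H](O)[C@]1(C)O2 | intermediate
9 | (3aR,7aR)-2,2,3a-trimethyl-7,7a-dihydro-3aH-1,3-benzodioxole-4,6(5H)-dione, the acetonide of (4R,5R)-4,5-dihydroxy-4-methylcyclohexane-1,3-dione | CC2(C)O[C@@H]1CC(=O)CC(=O)[C@]1(C)O2 | intermediate
10 | (3aR,7aR)-2,2,3a-trimethyl-4-oxo-3a,4,7,7a-tetrahydro-1,3-benzodioxol-6-yl trifluoromethanesulfonate | CC2(C)O[C@@H]1CC(OS(=O)(=O)C(F)(F)F)=CC(=O)[C@]1(C)O2 | intermediate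
11 | (3aR,7aR)-2,2,3a-trimethyl-4-oxo-3a,4,7,7a-tetrahydro-1,3-benzodioxole-6-carbaldehyde | CC2(C)O[C@@H]1CC(C=O)=CC(=O)[C@]1(C)O2 | intermediate
12 | acrolein | C=CC=O | starting material
13 | diethyl (1-hydroxyprop-2-en-1-yl)phosphonate (racemic) | CCOP(=O)(OCC)C(O)C=C | intermediate
14 | tert-butyl acrylate | C=CC(=O)OC(C)(C)C | starting material
15 | tert-butyl (2E)-4-(diethoxyphosphoryl)-4-hydroxybut-2-enoate (racemic) | CCOP(=O)(OCC)C(O)/C=C/C(=O)OC(C)(C)C | intermediate
16 | tert-butyl (2E)-4-(diethoxyphosphoryl)-4-[(methylsulfanyl)methoxy]but-2-enoate (racemic) | CCOP(=O)(OCC)C(OCSC)/C=C/C(=O)OC(C)(C)C | intermediate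
17 | tert-butyl (2E,4Z)-4-[(methylsulfanyl)methoxy]-5-[(3aR,7aR)-2,2,3a-trimethyl-4-oxo-3a,4,7,7a-tetrahydro-1,3-benzodioxol-6-yl]penta-2,4-dienoate | CC2(C)O[C@@H]1CC(/C=C(/C=C/C(=O)OC(C)(C)C)OCSC)=CC(=O)[C@]1(C)O2 | intermediate
18 | S,S-dimethylsulfonium triflate of 17 (O–CH2–SMe2(+) TfO(−)) | CC2(C)O[C@@H]1CC(/C=C(/C=C/C(=O)OC(C)(C)C)OC[S+](C)C)=CC(=O)[C@]1(C)O2.[O-]S(=O)(=O)C(F)(F)F | intermediate
19 | tert-butyl (E)-3-[(6R,7R)-6,7-(isopropylidenedioxy)-7-methyl-8-oxo-5,6,7,8-tetrahydro-1H-isochromen-3-yl]prop-2-enoate | CC3(C)O[C@@H]1CC2=C(COC(/C=C/C(=O)OC(C)(C)C)=C2)C(=O)[C@]1(C)O3 | intermediate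
20 | tert-butyl (E)-3-[(6R,7R)-6,7-dihydroxy-7-methyl-8-oxo-5,6,7,8-tetrahydro-1H-isochromen-3-yl]prop-2-enoate | O[C@@H]1CC2=C(COC(/C=C/C(=O)OC(C)(C)C)=C2)C(=O)[C@]1(C)O | intermediate
21 | 2,3,4-trimethoxy-6-methylbenzaldehyde | COc1cc(C)c(C=O)c(OC)c1OC | starting material
22 | 2,3,4-trihydroxy-6-methylbenzaldehyde | Cc1cc(O)c(O)c(O)c1C=O | intermediate
23 | 4-hydroxy-6-methyl-2,2-diphenyl-1,3-benzodioxole-5-carbaldehyde | Cc1cc2OC(c3ccccc3)(c3ccccc3)Oc2c(O)c1C=O | intermediate
24 | 4-methoxy-6-methyl-2,2-diphenyl-1,3-benzodioxole-5-carbaldehyde | COc1c(C=O)c(C)cc2OC(c3ccccc3)(c3ccccc3)Oc12 | intermediate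
25 | 4-methoxy-6-methyl-2,2-diphenyl-1,3-benzodioxole-5-carboxylic acid | COc1c(C(O)=O)c(C)cc2OC(c3ccccc3)(c3ccccc3)Oc12 | intermediate
26 | 4-methoxy-6-methyl-2,2-diphenyl-1,3-benzodioxole-5-carbonyl chloride | COc1c(C(Cl)=O)c(C)cc2OC(c3ccccc3)(c3ccccc3)Oc12 | intermediate
27 | (6R,7R)-3-[(E)-3-tert-butoxy-3-oxoprop-1-enyl]-7-hydroxy-7-methyl-8-oxo-5,6,7,8-tetrahydro-1H-isochromen-6-yl 4-methoxy-6-methyl-2,2-diphenyl-1,3-benzodioxole-5-carboxylate | COc1c(C(=O)O[C@@H]3CC4=C(COC(/C=C/C(=O)OC(C)(C)C)=C4)C(=O)[C@]3(C)O)c(C)cc2OC(c5ccccc5)(c5ccccc5)Oc12 | intermediate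
28 | (E)-3-[(6R,7R)-6-(3,4-dihydroxy-2-methoxy-6-methylbenzoyl)oxy-7-hydroxy-7-methyl-8-oxo-5,6,7,8-tetrahydro-1H-isochromen-3-yl]prop-2-enoic acid | COc1c(O)c(O)cc(C)c1C(=O)O[C@@H]1CC2=C(COC(/C=C/C(=O)O)=C2)C(=O)[C@]1(C)O | target

**Step count**

Total step count: 20.
Longest linear sequence: 13 steps (steps 1–8, 12, 13, 14, 19, 20; from 1 to 28).

**Steps most likely to fail**

Step 13 (proposed new method). The sulfonium salt may fail to ionize into the ring-closing pathway, because O2 is a weak donor while it is conjugated to the C8 ketone; hydrolysis or intermolecular alkylation on work-up would then compete with C1–C8a closure. The fallback sets out from enal 11 and comes back at 19, and uses known reaction types only. Conjugate hydrogenation (H2, Pd on carbon, EtOAc) of the C4a=C8a bond gives the keto aldehyde F1. Horner–Wadsworth–Emmons olefination with 16 (LiN(SiMe3)2, THF) gives the non-conjugated enol ether F2, in which O2 is an ordinary enol ether oxygen. Me3SiOTf/Et3N gives the only possible silyl enol ether F3 (C8=C8a). MeOTf with 2,6-di-tert-butyl-4-methylpyridine then triggers a Mukaiyama-type alkylation of the silyl enol ether by the O2-stabilized oxocarbenium ion, which closes C1–C8a and gives the dihydro ketone F4. DDQ dehydrogenation across C4a–C8a then returns to 19.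

Step 7. Sulfonylation may take place at the other enol oxygen (next to C7), which would transpose the ketone and the triflate and carry the wrong enone through steps 8 and 12. The fallback sets out from alcohol 7 and comes back at enal 11 without passing through a 1,3-dione. Dess–Martin oxidation of the free hydroxyl gives the β-acetoxy ketone F5, and DBU eliminates acetic acid to give the enone F6, whose regiochemistry is fixed by the position of the acetate. Conjugate addition of CH2=CHMgBr/CuBr·SMe2 with Me3SiCl trapping gives the silyl enol ether F7. Saegusa–Ito oxidation with Pd(OAc)2 gives the vinyl enone F8, and Lemieux–Johnson cleavage (OsO4 cat., NaIO4) of the terminal vinyl group gives 11.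

Step 19. Acyl transfer from the di-ortho-substituted benzoyl chloride to the secondary hydroxyl next to the quaternary C7 may be slow; acylation of the tertiary hydroxyl or amine-promoted β-elimination across C5–C6 could then compete. The fallback sets out from diol 20 (with acid chloride 26) and comes back at 27. It activates the nucleophile instead of relying on amine catalysis: Bu2Sn(OMe)2 in toluene converts the cis-diol into the dibutylstannylene acetal F9, in which the secondary oxygen is the reactive tin alkoxide, and treatment with 26 without any amine base, followed by aqueous work-up, should give 27.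

Further compounds
F1 | step 13 | (3aR,7aR)-2,2,3a-trimethyl-4-oxohexahydro-1,3-benzodioxole-6-carbaldehyde (both epimers at the formyl-bearing carbon) | CC2(C)O[C@@H]1CC(C=O)CC(=O)[C@]1(C)O2
F2 | step 13 | tert-butyl (2E,4Z)-4-[(methylsulfanyl)methoxy]-5-[(3aR,7aR)-2,2,3a-trimethyl-4-oxohexahydro-1,3-benzodioxol-6-yl]penta-2,4-dienoate | CC2(C)O[C@@H]1CC(/C=C(/C=C/C(=O)OC(C)(C)C)OCSC)CC(=O)[C@]1(C)O2
F3 | step 13 | trimethylsilyl enol ether of F2 (C8–OSiMe3, C8=C8a) | CC2(C)O[C@@H]1CC(/C=C(/C=C/C(=O)OC(C)(C)C)OCSC)C=C(O[Si](C)(C)C)[C@]1(C)O2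
F4 | step 13 | 4a,8a-dihydro derivative of 19 (hydrogens at C4a and C8a) | CC3(C)O[C@@H]1CC2C=C(/C=C/C(=O)OC(C)(C)C)OCC2C(=O)[C@]1(C)O3
F5 | step 7 | β-acetoxy ketone from 7 (free hydroxyl oxidized to the C8 ketone, acetate retained at C4a) | CC2(C)O[C@@H]1C[C@@H](OC(C)=O)CC(=O)[C@]1(C)O2
F6 | step 7 | (3aR,7aR)-2,2,3a-trimethyl-7,7a-dihydro-1,3-benzodioxol-4(3aH)-one | CC2(C)O[C@@H]1CC=CC(=O)[C@]1(C)O2
F7 | step 7 | trimethylsilyl enol ether of the 3-vinyl ketone (vinyl at C4a, C8–OSiMe3, C8=C8a) | CC2(C)O[C@@H]1CC(C=C)C=C(O[Si](C)(C)C)[C@]1(C)O2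
F8 | step 7 | (3aR,7aR)-6-ethenyl-2,2,3a-trimethyl-7,7a-dihydro-1,3-benzodioxol-4(3aH)-one | CC2(C)O[C@@H]1CC(C=C)=CC(=O)[C@]1(C)O2
F9 | step 19 | 6,7-O-dibutylstannylene acetal of 20 | CCCC[Sn]3(CCCC)O[C@@H]1CC2=C(COC(/C=C/C(=O)OC(C)(C)C)=C2)C(=O)[C@]1(C)O3
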